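# The target by alkoxide-directed nickel syn-diarylation of a 1-substituted indene

## Analysis of the target

The target is a 2,3-dihydro-1H-indene in which resorcinol ring A (hydroxyls on C4 and C6) is fused at C3a and C7a to the five-membered carbocycle, ring B. C1 carries the 4-hydroxybenzoyl group (C8 carbonyl and ring D), C2 the 4-hydroxyphenyl ring C and C3 the 3,5-dihydroxyphenyl ring E. The three contiguous stereocentres are (1R,2R,3R), which places all three substituents on one face of ring B, so the triad is all-cis. This is the crowded, less stable arrangement, and because C1–H is benzylic and alpha to the C8 ketone, any acid or base that enolises the ketone moves the aroyl group trans to ring C. The six free phenols make the compound polar and easily oxidised, so they stay masked to the end under groups that come off without acid or base. Ring B has no heteroatom, so the only handle near the stereotriad is the C8 oxygen, and the hard part is to place two different aryl groups on adjacent carbons, cis to each other and cis to a third, epimerisable substituent. The plan rests on one feature: rings E and C sit on C3 and C2 on the same face as the C1–C8 bond, which is the pattern left when two aryl groups add syn across C2=C3 of a 1-substituted indene from the face of its side chain while the C8 oxygen holds the metal.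

## Retrosynthetic reasoning

**17 to 16.** The six O–benzyl bonds are cut last. Benzyl is chosen because it leaves under neutral hydrogenolysis; once C8 is a ketone, C1 would not survive the Lewis acids that methyl ethers need. The forward step must cleave six ethers, one of them (on C4) crowded, without reducing the C8 carbonyl.

**16 to 15.** C8 is taken back to the carbinol. No bond is cut; what matters is the order of events. While C8 is sp3, C1–H of the indane is an ordinary benzylic hydrogen, and the same oxygen serves as the handle for the metal one step earlier. The oxidation must be neither basic nor acidic.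

**15 to 10, 13 and 14.** Both aryl–C(sp3) bonds of ring B are cut together: C3–ring E back to iodide 13 and C2–ring C back to boronic acid 14, leaving indene 10. These are the two bonds that lie cis to each other and cis to the side chain, which is what a syn addition across C2=C3 delivered from the C8 oxygen produces. Cutting elsewhere would leave the cis-diaryl unit to be made by reductions or protonations. The gain is two C–C bonds and two stereocentres in one step. The forward reaction must pick the face of the side chain, put ring E on C3 and ring C on C2, and leave the acidic C1–H of 10 alone.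

**10 to 9.** Ring B is opened at C2=C3 by a retro-metathesis to diene 9, in which C1 carries a vinyl group and ring A an ortho vinyl group. This is the one bond of ring B that can be closed under strictly neutral conditions. A shorter-looking path would join C1 to C8 on the intact five-membered ring by carbanion addition to 7 and then correct C1 by oxidation and asymmetric reduction. That path would pass through a C8 ketone on the unsaturated ring whose double bond moves into conjugation with the carbonyl, so C1 cannot be held. Setting C1 on an open chain and closing the ring afterwards keeps base away from the 1H-indene.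

**9 to 6 and 7.** C1–C8 is cut as an allylboration of aldehyde 7 by the γ-aryl allylboronate 6. This bond formation can set C1 and C8 together under catalyst control through a closed chair. The E geometry of 6 gives the anti pair, which is wanted because it turns ring D away from ring A in the later chelate.

**6 to 4 to 3.** Allylboronate 6 is the one-carbon homologue of alkenylboronate 4, and 4 comes from aldehyde 3 by olefination at the formyl carbon, which becomes C1. Two steps convert a formyl group into the E allylboron unit with no change of oxidation state elsewhere.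

**3 to 2 to 1.** The ortho vinyl group (the future C3) is cut back to bromide 2, and the C–Br bond to commercial aldehyde 1. Bromination ortho to the formyl group fixes the ring A pattern (C7a, C3a, C4–O, C6–O) at the outset.

**13 to 12 to 11.** Iodide 13 comes from the commercial dimethyl ether 11 by exchange of methyl for benzyl through diol 12, so that all six protecting groups of 16 are of one kind.

## Alternatives that were turned down

Alternative 1: a temporary hydroxyl on C1. The cut is at C3–ring E and C1–C2. In the forward key step Ni(OAc)2·4H2O (divalent nickel) with one enantiomer of a phosphinooxazoline ligand takes the aryl group of (3,5-dimethoxyphenyl)boronic acid A2 and places it on the alkyne of 1-{3,5-dimethoxy-2-[(4-methoxyphenyl)ethynyl]phenyl}-2-(4-methoxyphenyl)ethane-1,2-dione A1. The alkenylnickel formed from A1 and A2 turns about its double bond and adds to the C1 ketone, which closes ring B and gives the tertiary indenol [3-(3,5-dimethoxyphenyl)-1-hydroxy-4,6-dimethoxy-2-(4-methoxyphenyl)-1H-inden-1-yl](4-methoxyphenyl)methanone A3. In its favour, this arylative cyclisation is a known reaction type, so on precedent it is stronger than the chosen key step, and the catalyst sets the absolute configuration at a quaternary C1 that cannot epimerise and has no acidic hydrogen. Against it, for this target, the route leans on three difficult later operations. C2=C3 of A3 is tetrasubstituted with two aryl groups and would have to be hydrogenated under direction from a tertiary hydroxyl. The C1 oxygen must then be replaced by hydrogen through an enolate whose protonation has to be kinetic and against the thermodynamic preference. Six methyl ethers remain to be cleaved with a strong Lewis acid on the all-cis ketone, where C1 will epimerise. A1 is also a multi-step compound, whereas A2 is a simple reagent. By comparison, the chosen route makes both aryl-bearing centres directly at sp3 level with the C1 hydrogen already in place and unmasks under neutral conditions in fewer steps; the price is a key step without direct precedent.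

Alternative 2: a polyketide-type construction of ring A. The cut is at C3a–C4 and C7–C7a of ring A. In the forward key step the dianion of a cyclopentanone precursor that already carries the aroyl group and rings C and E is acylated at C3a by a ketal-protected acetoacetate (Claisen). Mild acid then unmasks the C6 ketone, and aldol closure of C7 onto C7a with aromatisation gives the tetramethyl ether A4 of the target's C1 epimer, with ring A as the free diol. In its favour, the resorcinol forms with unambiguous regiochemistry and no protecting group on ring A, and no transition-metal step of uncertain regiochemistry is involved; on that point it is stronger. Against it, for this target, C1 sits between two carbonyl groups throughout the key step and equilibrates to the trans configuration, so A4 is the wrong C1 epimer. Correcting it afterwards again means a contra-thermodynamic protonation. The enantiopure trisubstituted cyclopentanone is a multi-step problem of its own, and rings C, D and E of A4 still carry methyl ethers. By comparison, the chosen route sets C1 first and never places it alpha to a carbonyl until the penultimate step.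

Alternative 3: aryne insertion. The cut is at C1–C7a and C3–C3a, the two benzylic bonds to ring A. In the forward key step CsF releases a dimethoxy aryne from its ortho-silyl triflate precursor, and a 1,3-diketone adds and fragments, formally inserting the aryne into its α-carbon–carbonyl bond. The product is 2-[2-(3,5-dimethoxybenzoyl)-3,5-dimethoxyphenyl]-1-(4-methoxyphenyl)ethanone A5. In its favour, it is convergent, uses a known reaction class, and joins both benzylic carbons to ring A in one step from simple materials; on convergence and precedent it is stronger. Against it, for this target, A5 is achiral and lacks C2 and ring C. The sense of addition to the unsymmetrical aryne and the choice of migrating acyl group are both open. Ring B must still be closed and all three stereocentres made afterwards, with no handle for absolute configuration, and the methyl ether problem remains. By comparison, the chosen strategy addresses the stereotriad directly, two centres in the key step and the third before it, whereas the path through A5 leaves all three open.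

Key step: step 9

## Remarks and assumptions

- Compounds 1, 7, 11 and 14 are taken to be commercial.
- The sense of induction of the phosphoric acid in step 5 (Si face of the aldehyde with the S catalyst) is assigned by analogy with simple aryl aldehydes. If it proves opposite, the antipodal catalyst is used.
- In step 9 the boronic acid is kept in excess over the hydroxide, so that the base is present as the trihydroxyborate and the medium is only weakly basic.

## Route

Step 1
Reactants: 1 3,5-bis(benzyloxy)benzaldehyde
Product: 2 2-bromo-3,5-bis(benzyloxy)benzaldehyde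
Conditions: NBS (1.0 equiv), MeCN, 0 °C to rt
Reagents that add atoms: N-bromosuccinimide, O=C1CCC(=O)N1Br
Why: Electrophilic aromatic bromination; C2 is ortho and para to the two benzyloxy groups and less shielded than C4 between them, the selectivity known for 3,5-dialkoxybenzaldehydes, and the benzyl rings are not activated enough to compete.

Step 2
Reactants: 2 2-bromo-3,5-bis(benzyloxy)benzaldehyde
Product: 3 3,5-bis(benzyloxy)-2-ethenylbenzaldehyde
Conditions: potassium vinyltrifluoroborate, Pd(OAc)2 (5 mol %), SPhos (10 mol %), K2CO3, 1,4-dioxane–H2O, 85 °C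
Reagents that add atoms: potassium vinyltrifluoroborate, [K+].C=C[B-](F)(F)F
Why: Suzuki–Miyaura vinylation; a bulky biaryl phosphine copes with the doubly ortho-substituted, electron-rich bromide, and the aldehyde and benzyl ethers are inert.

Step 3
Reactants: 3 3,5-bis(benzyloxy)-2-ethenylbenzaldehyde
Product: 4 2-{(E)-2-[3,5-bis(benzyloxy)-2-ethenylphenyl]ethenyl}-4,4,5,5-tetramethyl-1,3,2-dioxaborolane
Conditions: CH2(Bpin)2, LiTMP, THF, 0 °C; then 3, −78 °C to rt
Reagents that add atoms: bis[(pinacolato)boryl]methane, CC1(C)OB(CB2OC(C)(C)C(C)(C)O2)OC1(C)C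
Why: Boron-Wittig olefination: the α-boryl carbanion adds to the aldehyde and syn elimination of B–O gives the alkenylboronate, E being the geometry favoured with aryl aldehydes; the styrene is not touched.

Step 4
Reactants: 4 2-{(E)-2-[3,5-bis(benzyloxy)-2-ethenylphenyl]ethenyl}-4,4,5,5-tetramethyl-1,3,2-dioxaborolane
Product: 6 2-{(E)-3-[3,5-bis(benzyloxy)-2-ethenylphenyl]prop-2-en-1-yl}-4,4,5,5-tetramethyl-1,3,2-dioxaborolane, via lithium chloromethyl boronate complex 5 (not isolated)
Conditions: ICH2Cl, n-BuLi, THF, −78 °C to rt
Reagents that add atoms: chloroiodomethane, ClCI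
Why: Matteson homologation: chloromethyllithium from iodine–lithium exchange adds to boron, and the alkenyl group migrates to carbon with loss of chloride and retention of the E geometry, giving the γ-aryl allylboronate.

Step 5
Reactants: 6 2-{(E)-3-[3,5-bis(benzyloxy)-2-ethenylphenyl]prop-2-en-1-yl}-4,4,5,5-tetramethyl-1,3,2-dioxaborolane; 7 4-(benzyloxy)benzaldehyde
Product: 9 (1S,2R)-1-[4-(benzyloxy)phenyl]-2-[3,5-bis(benzyloxy)-2-ethenylphenyl]but-3-en-1-ol, via pinacol borate ester 8 (not isolated)
Conditions: (S)-3,3'-bis(2,4,6-triisopropylphenyl)-1,1'-binaphthyl-2,2'-diyl hydrogen phosphate (5 mol %), 4 Å MS, toluene, −30 °C; aqueous NaHCO3 work-up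
Reagents that add atoms: none
Why: Chiral phosphoric acid-catalysed allylboration through a Zimmerman–Traxler chair; the E boronate places its aryl group equatorial and gives the anti relation of C8 and C1, and the catalyst selects the Si face of the aldehyde, so C8 should be S and C1 R.

Step 6
Reactants: 9 (1S,2R)-1-[4-(benzyloxy)phenyl]-2-[3,5-bis(benzyloxy)-2-ethenylphenyl]but-3-en-1-ol
Product: 10 (S)-[4-(benzyloxy)phenyl][(1R)-4,6-bis(benzyloxy)-1H-inden-1-yl]methanol
Conditions: second-generation Grubbs catalyst RuCl2(=CHPh)(PCy3)(H2IMes) (5 mol %), 1,4-benzoquinone (10 mol %), CH2Cl2, 40 °C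
Reagents that add atoms: none
Why: Ring-closing metathesis of the allylic vinyl group onto the styrene closes ring B at C2=C3 with loss of ethene; the medium is neutral, so the C1 centre from step 5 is kept and the double bond stays in place, and benzoquinone intercepts ruthenium hydrides that could move it.

Step 7
Reactants: 11 1-iodo-3,5-dimethoxybenzene
Product: 12 5-iodobenzene-1,3-diol
Conditions: BBr3, CH2Cl2, −78 °C to rt; then H2O
Reagents that add atoms: none
Why: Lewis acid cleavage of aryl methyl ethers; the aryl iodide is stable to BBr3.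

Step 8
Reactants: 12 5-iodobenzene-1,3-diol
Product: 13 1,3-bis(benzyloxy)-5-iodobenzene
Conditions: BnBr, K2CO3, DMF, 60 °C
Reagents that add atoms: benzyl bromide, BrCc1ccccc1
Why: Williamson etherification of both phenols; it puts ring E under the same neutral-labile protection as the rest of the molecule.

Step 9
Reactants: 10 (S)-[4-(benzyloxy)phenyl][(1R)-4,6-bis(benzyloxy)-1H-inden-1-yl]methanol; 13 1,3-bis(benzyloxy)-5-iodobenzene; 14 4-(benzyloxy)phenylboronic acid
Product: 15 (S)-[4-(benzyloxy)phenyl]{(1R,2R,3R)-4,6-bis(benzyloxy)-2-[4-(benzyloxy)phenyl]-3-[3,5-bis(benzyloxy)phenyl]-2,3-dihydro-1H-inden-1-yl}methanol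
Conditions: Ni(cod)2 (15 mol %), 13 (1.5 equiv), 14 (3 equiv), powdered NaOH (2 equiv), s-BuOH–THF, 0 °C to rt
Reagents that add atoms: none
Why: Proposed new method: zerovalent nickel inserts into the C–I bond of 13 and the C8 hydroxyl of 10 replaces iodide on nickel (the borate takes the proton), so an aryl nickel alkoxide sits over the face of ring B that carries the side chain. C2=C3 then inserts syn into the Ni–aryl bond, ring E going to C3 and nickel to C2 within a five-membered O–C8–C1–C2–Ni chelate; no ring of the product is closed. Neither C1–H nor C3–H is syn to nickel, so β-hydride elimination is shut, and transmetallation from the trihydroxyborate of 14 followed by C(sp3)–C(sp2) reductive elimination with retention puts ring C on C2 on the same face. Both new stereocentres (C3 at insertion, C2 at reductive elimination) are thus set by the existing C1 centre through the nickel-bound oxygen, giving the all-cis (1R,2R,3R) triad. The closest known reaction type is the nickel-catalysed syn-1,2-diarylation of alkenyl ketones, amides and carboxylates with an aryl iodide and an arylboron reagent, in which a native carbonyl oxygen holds the metal; new here are an alkoxide as director and an indene (a cyclic styrene) as the alkene. The step needs three selectivities: face (the chelate, helped by the anti C8 configuration from step 5, which turns ring D outwards), regiochemistry (the five-membered chelate and the ortho/para alkoxy groups of ring A, which polarise C2=C3 so that C3 takes the migrating aryl group and C2 the metal, against the usual preference for benzylic nickel) and chemoselectivity for the alkene over the acidic C1–H, secured by keeping NaOH below the amount of 14 so that all hydroxide is bound as borate.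

Step 10
Reactants: 15 (S)-[4-(benzyloxy)phenyl]{(1R,2R,3R)-4,6-bis(benzyloxy)-2-[4-(benzyloxy)phenyl]-3-[3,5-bis(benzyloxy)phenyl]-2,3-dihydro-1H-inden-1-yl}methanol
Product: 16 [4-(benzyloxy)phenyl]{(1R,2R,3R)-4,6-bis(benzyloxy)-2-[4-(benzyloxy)phenyl]-3-[3,5-bis(benzyloxy)phenyl]-2,3-dihydro-1H-inden-1-yl}methanone
Conditions: Dess–Martin periodinane, NaHCO3, CH2Cl2, 0 °C
Reagents that add atoms: none
Why: Dess–Martin oxidation of the secondary benzylic carbinol under bicarbonate buffer; C1–H becomes acidic only now and meets neither strong base nor strong acid, so C1, C2 and C3 should be unchanged.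

Step 11
Reactants: 16 [4-(benzyloxy)phenyl]{(1R,2R,3R)-4,6-bis(benzyloxy)-2-[4-(benzyloxy)phenyl]-3-[3,5-bis(benzyloxy)phenyl]-2,3-dihydro-1H-inden-1-yl}methanone
Product: 17 (4-hydroxyphenyl)[(1R,2R,3R)-4,6-dihydroxy-3-(3,5-dihydroxyphenyl)-2-(4-hydroxyphenyl)-2,3-dihydro-1H-inden-1-yl]methanone
Conditions: H2 (1 atm), Pd(OH)2 on carbon, EtOAc–MeOH, rt
Reagents that add atoms: none
Why: Hydrogenolysis of the six aryl benzyl ethers in a neutral medium; the hindered, electron-rich aryl ketone is reduced much more slowly, and without acid or base C1 should not epimerise.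

## Compound list

1 | 3,5-bis(benzyloxy)benzaldehyde | O=Cc1cc(OCc2ccccc2)cc(OCc2ccccc2)c1 | starting material
2 | 2-bromo-3,5-bis(benzyloxy)benzaldehyde | O=Cc1cc(OCc2ccccc2)cc(OCc2ccccc2)c1Br | intermediate
3 | 3,5-bis(benzyloxy)-2-ethenylbenzaldehyde | O=Cc1cc(OCc2ccccc2)cc(OCc2ccccc2)c1C=C | intermediate
4 | 2-{(E)-2-[3,5-bis(benzyloxy)-2-ethenylphenyl]ethenyl}-4,4,5,5-tetramethyl-1,3,2-dioxaborolane | CC1(C)OB(/C=C/c2cc(OCc3ccccc3)cc(OCc3ccccc3)c2C=C)OC1(C)C | intermediate
5 | lithium (chloromethyl){(E)-2-[3,5-bis(benzyloxy)-2-ethenylphenyl]ethenyl}(pinacolato)borate | [Li+].ClC[B-]1(/C=C/c2cc(OCc3ccccc3)cc(OCc3ccccc3)c2C=C)OC(C)(C)C(C)(C)O1 | intermediate (not isolated)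
6 | 2-{(E)-3-[3,5-bis(benzyloxy)-2-ethenylphenyl]prop-2-en-1-yl}-4,4,5,5-tetramethyl-1,3,2-dioxaborolane | CC1(C)OB(C/C=C/c2cc(OCc3ccccc3)cc(OCc3ccccc3)c2C=C)OC1(C)C | intermediate
7 | 4-(benzyloxy)benzaldehyde | O=Cc1ccc(OCc2ccccc2)cc1 | starting material
8 | 2-{(1S,2R)-1-[4-(benzyloxy)phenyl]-2-[3,5-bis(benzyloxy)-2-ethenylphenyl]but-3-en-1-yloxy}-4,4,5,5-tetramethyl-1,3,2-dioxaborolane | CC1(C)OB(O[C@H](c2ccc(OCc3ccccc3)cc2)[C@H](C=C)c2cc(OCc3ccccc3)cc(OCc3ccccc3)c2C=C)OC1(C)C | intermediate (not isolated)
9 | (1S,2R)-1-[4-(benzyloxy)phenyl]-2-[3,5-bis(benzyloxy)-2-ethenylphenyl]but-3-en-1-ol (anti) | O[C@H](c1ccc(OCc2ccccc2)cc1)[C@H](C=C)c1cc(OCc2ccccc2)cc(OCc2ccccc2)c1C=C | intermediate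
10 | (S)-[4-(benzyloxy)phenyl][(1R)-4,6-bis(benzyloxy)-1H-inden-1-yl]methanol | O[C@H](c1ccc(OCc2ccccc2)cc1)[C@H]1c2cc(OCc3ccccc3)cc(OCc3ccccc3)c2C=C1 | intermediate (precursor of the key step)
11 | 1-iodo-3,5-dimethoxybenzene | COc1cc(I)cc(OC)c1 | starting material
12 | 5-iodobenzene-1,3-diol | Oc1cc(O)cc(I)c1 | intermediate
13 | 1,3-bis(benzyloxy)-5-iodobenzene | Ic1cc(OCc2ccccc2)cc(OCc2ccccc2)c1 | intermediate
14 | 4-(benzyloxy)phenylboronic acid | OB(O)c1ccc(OCc2ccccc2)cc1 | starting material
15 | (S)-[4-(benzyloxy)phenyl]{(1R,2R,3R)-4,6-bis(benzyloxy)-2-[4-(benzyloxy)phenyl]-3-[3,5-bis(benzyloxy)phenyl]-2,3-dihydro-1H-inden-1-yl}methanol (all-cis) | O[C@H](c1ccc(OCc2ccccc2)cc1)[C@H]1c2cc(OCc3ccccc3)cc(OCc3ccccc3)c2[C@@H](c2cc(OCc3ccccc3)cc(OCc3ccccc3)c2)[C@H]1c1ccc(OCc2ccccc2)cc1 | intermediate (product of the key step)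
16 | [4-(benzyloxy)phenyl]{(1R,2R,3R)-4,6-bis(benzyloxy)-2-[4-(benzyloxy)phenyl]-3-[3,5-bis(benzyloxy)phenyl]-2,3-dihydro-1H-inden-1-yl}methanone | O=C(c1ccc(OCc2ccccc2)cc1)[C@H]1c2cc(OCc3ccccc3)cc(OCc3ccccc3)c2[C@@H](c2cc(OCc3ccccc3)cc(OCc3ccccc3)c2)[C@H]1c1ccc(OCc2ccccc2)cc1 | intermediate
17 | (4-hydroxyphenyl)[(1R,2R,3R)-4,6-dihydroxy-3-(3,5-dihydroxyphenyl)-2-(4-hydroxyphenyl)-2,3-dihydro-1H-inden-1-yl]methanone | O=C(c1ccc(O)cc1)[C@H]1c2cc(O)cc(O)c2[C@@H](c2cc(O)cc(O)c2)[C@H]1c1ccc(O)cc1 | target

## Step count

Total: 11 steps. Longest linear sequence: 9 steps (steps 1 to 6, then 9 to 11). The ring E iodide is a two-step side branch (steps 7 and 8).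

## Least certain steps

**Step 9 (key step, new method).** Several processes can compete with the intended addition. The first is insertion with the opposite orientation, nickel ending on the benzylic C3 in a six-membered chelate, because aryl nickel species normally add to styrenes in that sense and C3 is shielded by the C4 benzyloxy group. This would interchange rings C and E; inside the same step it is answered by exchanging the roles of the partners (ring C as the iodide, ring E as the boronic acid), which leads to 15 again. The second is β-hydride loss from the nickel alkoxide at C8, which oxidises the carbinol at the expense of the iodide. The third is proton abstraction from C1 of the indene (pKa about 20), followed by double-bond migration, retro-addition to the aldehyde or loss of water. The others are direct biaryl coupling of the two aryl partners and addition on the face away from the side chain if the oxygen does not bind nickel.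

Fallback with known chemistry, from 10 back to 15: the aryl groups are placed on an sp2 C2=C3 and the cis relation to the side chain is made by hydrogenation from the open face. Compound 10 is silylated (TBSCl, imidazole, DMF) to tert-butyl{(S)-[4-(benzyloxy)phenyl][(1R)-4,6-bis(benzyloxy)-1H-inden-1-yl]methoxy}dimethylsilane F1. Mukaiyama hydration (Co(acac)2, PhSiH3, O2, THF) puts oxygen on the benzylic C3 and gives (3R)-5,7-bis(benzyloxy)-3-{(S)-[4-(benzyloxy)phenyl][(tert-butyldimethylsilyl)oxy]methyl}-2,3-dihydro-1H-inden-1-ol F2 as a mixture at the carbinol carbon. Dess–Martin oxidation converts it to (3R)-5,7-bis(benzyloxy)-3-{(S)-[4-(benzyloxy)phenyl][(tert-butyldimethylsilyl)oxy]methyl}-2,3-dihydro-1H-inden-1-one F3, in which the old C1 is beta to the ketone and no longer acidic. Palladium-catalysed ketone α-arylation with 1-(benzyloxy)-4-bromobenzene (Pd2(dba)3, XPhos, NaOtBu, toluene, 70 °C) gives (3R)-5,7-bis(benzyloxy)-2-[4-(benzyloxy)phenyl]-3-{(S)-[4-(benzyloxy)phenyl][(tert-butyldimethylsilyl)oxy]methyl}-2,3-dihydro-1H-inden-1-one F4. 3,5-Bis(benzyloxy)phenyllithium (from 13 and n-BuLi, transmetallated to CeCl3) adds to the carbonyl to give (3R)-5,7-bis(benzyloxy)-2-[4-(benzyloxy)phenyl]-1-[3,5-bis(benzyloxy)phenyl]-3-{(S)-[4-(benzyloxy)phenyl][(tert-butyldimethylsilyl)oxy]methyl}-2,3-dihydro-1H-inden-1-ol F5. Burgess reagent in toluene at 50 °C, chosen over a protic acid so that the benzylic silyl ether is not ionised, dehydrates it to tert-butyl{(S)-[4-(benzyloxy)phenyl][(1S)-4,6-bis(benzyloxy)-2-[4-(benzyloxy)phenyl]-3-[3,5-bis(benzyloxy)phenyl]-1H-inden-1-yl]methoxy}dimethylsilane F6; the descriptor at C1 changes by the sequence rule only, and the spatial arrangement is that of 10. Hydrogenation with [Ir(cod)(PCy3)(py)]PF6 (H2, CH2Cl2), a catalyst type that reduces tetrasubstituted alkenes and spares benzyl ethers, should deliver both hydrogens to the face opposite the C1 side chain, which pushes rings C and E cis to it and gives tert-butyl{(S)-[4-(benzyloxy)phenyl][(1R,2R,3R)-4,6-bis(benzyloxy)-2-[4-(benzyloxy)phenyl]-3-[3,5-bis(benzyloxy)phenyl]-2,3-dihydro-1H-inden-1-yl]methoxy}dimethylsilane F7. Bu4NF removes the silyl group and returns 15. The indene stage of this sequence is handled only under neutral conditions, so the acidic C1–H is not at risk.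

**Step 5 (allylboration).** The enantio- and diastereocontrol may be eroded by the uncatalysed background addition, because the electron-rich aldehyde and the ortho-substituted γ-aryl group slow the catalysed pathway.

Fallback, from 6 and 7 back to 9: the uncatalysed allylboration (toluene, rt) goes through the same chair and gives the racemic anti alcohol rac-(1S,2R)-1-[4-(benzyloxy)phenyl]-2-[3,5-bis(benzyloxy)-2-ethenylphenyl]but-3-en-1-ol F8. Esterification with (S)-2-methoxy-2-phenylacetic acid (DCC, DMAP) and chromatographic separation of the diastereomers gives (1S,2R)-1-[4-(benzyloxy)phenyl]-2-[3,5-bis(benzyloxy)-2-ethenylphenyl]but-3-en-1-yl (S)-2-methoxy-2-phenylacetate F9. Methanolysis (K2CO3, MeOH) returns 9. This is resolution in place of catalyst control.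

**Step 4 (Matteson homologation).** Double homologation or attack of n-BuLi on boron may compete with the iodine–lithium exchange, and the allylboronate may suffer boron migration or protodeboronation during isolation.

Fallback, from 3 back to 6: Horner–Wadsworth–Emmons olefination with triethyl phosphonoacetate (NaH, THF) gives ethyl (E)-3-[3,5-bis(benzyloxy)-2-ethenylphenyl]prop-2-enoate F10. DIBAL-H (CH2Cl2, −78 °C) gives (E)-3-[3,5-bis(benzyloxy)-2-ethenylphenyl]prop-2-en-1-ol F11. Palladium-catalysed borylation of the allylic alcohol with B2pin2 (Pd(MeCN)4(BF4)2, DMSO–MeOH) gives the linear E allylboronate 6.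

**Step 11 (global debenzylation).** The C8 carbonyl may be reduced (to the carbinol and on to the methylene) during the long exposure that the hindered C4 ether needs, and C1 may epimerise on the catalyst surface.

Fallback, from 16 directly to 17: BCl3 with pentamethylbenzene as cation scavenger (CH2Cl2, −78 °C). This is a non-reductive ether cleavage at low temperature that takes the benzyl groups off as benzyl cations and makes no new compound.

## Further compounds

F1 | step 9 | tert-butyl{(S)-[4-(benzyloxy)phenyl][(1R)-4,6-bis(benzyloxy)-1H-inden-1-yl]methoxy}dimethylsilane | CC(C)(C)[Si](C)(C)O[C@H](c1ccc(OCc2ccccc2)cc1)[C@H]1c2cc(OCc3ccccc3)cc(OCc3ccccc3)c2C=C1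
F2 | step 9 | (3R)-5,7-bis(benzyloxy)-3-{(S)-[4-(benzyloxy)phenyl][(tert-butyldimethylsilyl)oxy]methyl}-2,3-dihydro-1H-inden-1-ol (mixture at C1) | CC(C)(C)[Si](C)(C)O[C@H](c1ccc(OCc2ccccc2)cc1)[C@H]1c2cc(OCc3ccccc3)cc(OCc3ccccc3)c2C(O)C1
F3 | step 9 | (3R)-5,7-bis(benzyloxy)-3-{(S)-[4-(benzyloxy)phenyl][(tert-butyldimethylsilyl)oxy]methyl}-2,3-dihydro-1H-inden-1-one | CC(C)(C)[Si](C)(C)O[C@H](c1ccc(OCc2ccccc2)cc1)[C@H]1c2cc(OCc3ccccc3)cc(OCc3ccccc3)c2C(=O)C1
F4 | step 9 | (3R)-5,7-bis(benzyloxy)-2-[4-(benzyloxy)phenyl]-3-{(S)-[4-(benzyloxy)phenyl][(tert-butyldimethylsilyl)oxy]methyl}-2,3-dihydro-1H-inden-1-one (mixture at C2) | CC(C)(C)[Si](C)(C)O[C@H](c1ccc(OCc2ccccc2)cc1)[C@H]1c2cc(OCc3ccccc3)cc(OCc3ccccc3)c2C(=O)C1c1ccc(OCc2ccccc2)cc1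
F5 | step 9 | (3R)-5,7-bis(benzyloxy)-2-[4-(benzyloxy)phenyl]-1-[3,5-bis(benzyloxy)phenyl]-3-{(S)-[4-(benzyloxy)phenyl][(tert-butyldimethylsilyl)oxy]methyl}-2,3-dihydro-1H-inden-1-ol (mixture at C1 and C2) | CC(C)(C)[Si](C)(C)O[C@H](c1ccc(OCc2ccccc2)cc1)[C@H]1c2cc(OCc3ccccc3)cc(OCc3ccccc3)c2C(O)(c2cc(OCc3ccccc3)cc(OCc3ccccc3)c2)C1c1ccc(OCc2ccccc2)cc1
F6 | step 9 | tert-butyl{(S)-[4-(benzyloxy)phenyl][(1S)-4,6-bis(benzyloxy)-2-[4-(benzyloxy)phenyl]-3-[3,5-bis(benzyloxy)phenyl]-1H-inden-1-yl]methoxy}dimethylsilane | CC(C)(C)[Si](C)(C)O[C@H](c1ccc(OCc2ccccc2)cc1)[C@H]1c2cc(OCc3ccccc3)cc(OCc3ccccc3)c2C(c2cc(OCc3ccccc3)cc(OCc3ccccc3)c2)=C1c1ccc(OCc2ccccc2)cc1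
F7 | step 9 | tert-butyl{(S)-[4-(benzyloxy)phenyl][(1R,2R,3R)-4,6-bis(benzyloxy)-2-[4-(benzyloxy)phenyl]-3-[3,5-bis(benzyloxy)phenyl]-2,3-dihydro-1H-inden-1-yl]methoxy}dimethylsilane | CC(C)(C)[Si](C)(C)O[C@H](c1ccc(OCc2ccccc2)cc1)[C@H]1c2cc(OCc3ccccc3)cc(OCc3ccccc3)c2[C@@H](c2cc(OCc3ccccc3)cc(OCc3ccccc3)c2)[C@H]1c1ccc(OCc2ccccc2)cc1
F8 | step 5 | rac-(1S,2R)-1-[4-(benzyloxy)phenyl]-2-[3,5-bis(benzyloxy)-2-ethenylphenyl]but-3-en-1-ol (racemic anti, both enantiomers written) | O[C@H](c1ccc(OCc2ccccc2)cc1)[C@H](C=C)c1cc(OCc2ccccc2)cc(OCc2ccccc2)c1C=C.O[C@@H](c1ccc(OCc2ccccc2)cc1)[C@@H](C=C)c1cc(OCc2ccccc2)cc(OCc2ccccc2)c1C=C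
F9 | step 5 | (1S,2R)-1-[4-(benzyloxy)phenyl]-2-[3,5-bis(benzyloxy)-2-ethenylphenyl]but-3-en-1-yl (S)-2-methoxy-2-phenylacetate | CO[C@H](C(=O)O[C@H](c1ccc(OCc2ccccc2)cc1)[C@H](C=C)c1cc(OCc2ccccc2)cc(OCc2ccccc2)c1C=C)c1ccccc1
F10 | step 4 | ethyl (E)-3-[3,5-bis(benzyloxy)-2-ethenylphenyl]prop-2-enoate | CCOC(=O)/C=C/c1cc(OCc2ccccc2)cc(OCc2ccccc2)c1C=C
F11 | step 4 | (E)-3-[3,5-bis(benzyloxy)-2-ethenylphenyl]prop-2-en-1-ol | OC/C=C/c1cc(OCc2ccccc2)cc(OCc2ccccc2)c1C=C
F0 | step 11 | none | none
A1 | alternative 1 | 1-{3,5-dimethoxy-2-[(4-methoxyphenyl)ethynyl]phenyl}-2-(4-methoxyphenyl)ethane-1,2-dione | COc1ccc(cc1)C(=O)C(=O)c1cc(OC)cc(OC)c1C#Cc1ccc(OC)cc1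
A2 | alternative 1 | (3,5-dimethoxyphenyl)boronic acid | COc1cc(cc(OC)c1)B(O)O
A3 | alternative 1 | [3-(3,5-dimethoxyphenyl)-1-hydroxy-4,6-dimethoxy-2-(4-methoxyphenyl)-1H-inden-1-yl](4-methoxyphenyl)methanone, single C1 enantiomer | O=C(c1ccc(OC)cc1)[C@@]1(O)c2cc(OC)cc(OC)c2C(c2cc(OC)cc(OC)c2)=C1c1ccc(OC)cc1
A4 | alternative 2 | [4,6-dihydroxy-3-(3,5-dimethoxyphenyl)-2-(4-methoxyphenyl)-2,3-dihydro-1H-inden-1-yl](4-methoxyphenyl)methanone with rings C and E cis and C1 trans | O=C(c1ccc(OC)cc1)[C@@H]1c2cc(O)cc(O)c2[C@@H](c2cc(OC)cc(OC)c2)[C@H]1c1ccc(OC)cc1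
A5 | alternative 3 | 2-[2-(3,5-dimethoxybenzoyl)-3,5-dimethoxyphenyl]-1-(4-methoxyphenyl)ethanone | COc1ccc(cc1)C(=O)Cc1cc(OC)cc(OC)c1C(=O)c1cc(OC)cc(OC)c1
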